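**Retrosynthetic overview**

- Feature: the CH2–CH2 bridge between ring A (the methoxy ring) and ring D (the para-phenylene) sits on ring A ortho to the A–O–B ether carbon (the carbon flanked by OMe) and on ring D para to the D–O–C ether carbon. One carbonyl carbon in its place activates both ether carbons for SNAr and is exactly one carbon short of the bridge.
- Target 17 ⇐ H2/Pd-C (alkyne to CH2CH2, O-benzyl cleavage) ⇐ 18-membered diarylalkyne 16 ⇐ one-carbon insertion (Colvin / Fritsch–Buttenberg–Wiechell) into the 17-membered diaryl ketone 13.
- 13 ⇐ macrocyclic SNAr (D–O–C ether, fluoride para to the ketone) of seco-phenol 12 ⇐ Wittig / diimide from keto-aldehyde 7 and phosphonium salt 10.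
- 7 ⇐ aryl Grignard addition / oxidation of aldehyde 3 ⇐ SNAr of 2-fluoro-3-methoxybenzaldehyde with 3-hydroxybenzyl alcohol. The crowded A–O–B ether is made intermolecularly while the future ketone carbon is still the more strongly activating aldehyde.
- Ring order: all four benzene rings are bought; the only ring formed is the macrocycle, closed 17-membered in step 8 and enlarged to 18 in step 9.

Key step: step 9

Assumption: the target has no stereocentre and no configurationally stable axis or plane at room temperature, so it is treated as achiral and no stereocontrol is required.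

**Step 1**
Reactants: 1 2-fluoro-3-methoxybenzaldehyde; 2 3-hydroxybenzyl alcohol
Product: 3 2-[3-(hydroxymethyl)phenoxy]-3-methoxybenzaldehyde
Conditions: K2CO3, DMF, 100 °C
Reagents that add atoms: none
Why: SNAr (addition–elimination) at the fluoride ortho to the formyl group, in which carbonate generates only the phenoxide of 2 so that the benzylic hydroxyl stays free and the crowded ether next to OMe is formed intermolecularly.

**Step 2**
Reactants: 3 2-[3-(hydroxymethyl)phenoxy]-3-methoxybenzaldehyde; 4 1-bromo-4-fluorobenzene
Product: 6 (4-fluorophenyl){2-[3-(hydroxymethyl)phenoxy]-3-methoxyphenyl}methanol (racemic), via 4-fluorophenylmagnesium bromide 5 (not isolated)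
Conditions: 4, Mg, cat. I2, THF, reflux; then 3 (0.4 equiv relative to 5), THF, 0 °C → rt; aq NH4Cl
Reagents that add atoms: none
Why: Grignard formation by selective insertion into the C–Br bond and 1,2-addition to the aldehyde, with one equivalent consumed by the free hydroxyl; the new carbinol centre is racemic and is erased in step 3.

**Step 3**
Reactants: 6 (4-fluorophenyl){2-[3-(hydroxymethyl)phenoxy]-3-methoxyphenyl}methanol
Product: 7 3-[2-(4-fluorobenzoyl)-6-methoxyphenoxy]benzaldehyde
Conditions: Dess–Martin periodinane (2.5 equiv), CH2Cl2, rt
Reagents that add atoms: none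
Why: Dess–Martin oxidation should convert both benzylic alcohols in one operation, the diaryl carbinol to the diaryl ketone and the primary alcohol to the aldehyde, without over-oxidation.

**Step 4**
Reactants: 8 4-(benzyloxy)-3-hydroxybenzaldehyde
Product: 9 2-(benzyloxy)-5-(hydroxymethyl)phenol
Conditions: NaBH4, MeOH, 0 °C
Reagents that add atoms: none
Why: Borohydride reduction of an aromatic aldehyde, which leaves the phenol and the benzyl ether untouched.

**Step 5**
Reactants: 9 2-(benzyloxy)-5-(hydroxymethyl)phenol
Product: 10 {[4-(benzyloxy)-3-hydroxyphenyl]methyl}triphenylphosphonium bromide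
Conditions: PPh3·HBr, MeCN, reflux
Reagents that add atoms: triphenylphosphine hydrobromide, Br.c1ccc(cc1)P(c1ccccc1)c1ccccc1
Why: Direct phosphonium salt formation from an electron-rich benzylic alcohol, which ionises readily (para-alkoxybenzyl cation) and is captured by triphenylphosphine, the phenol and benzyl ether being tolerated.

**Step 6**
Reactants: 10 {[4-(benzyloxy)-3-hydroxyphenyl]methyl}triphenylphosphonium bromide; 7 3-[2-(4-fluorobenzoyl)-6-methoxyphenoxy]benzaldehyde
Product: 11 (4-fluorophenyl)[2-(3-{2-[4-(benzyloxy)-3-hydroxyphenyl]ethenyl}phenoxy)-3-methoxyphenyl]methanone (E/Z mixture)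
Conditions: 10, NaHMDS (2.1 equiv), THF, 0 °C; then 7, 0 °C → rt; dilute aq HCl work-up
Reagents that add atoms: none
Why: Wittig olefination with a semi-stabilised benzylic ylide (generated as the phenoxide-ylide with two equivalents of base), which should react with the aldehyde far faster than with the hindered diaryl ketone; the E/Z ratio is irrelevant because the alkene is saturated in step 7.

**Step 7**
Reactants: 11 (4-fluorophenyl)[2-(3-{2-[4-(benzyloxy)-3-hydroxyphenyl]ethenyl}phenoxy)-3-methoxyphenyl]methanone
Product: 12 (4-fluorophenyl)[2-(3-{2-[4-(benzyloxy)-3-hydroxyphenyl]ethyl}phenoxy)-3-methoxyphenyl]methanone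
Conditions: KO2CN=NCO2K (excess, in portions), AcOH, pyridine–MeOH, rt → 40 °C
Reagents that add atoms: none
Why: Diimide reduction transfers H2 to the non-polar C=C only, sparing the diaryl ketone, the aryl fluoride and the benzyl ether; the azodicarboxylate source is chosen over sulfonyl hydrazides so that no hydrazone can form at the ketone.

**Step 8**
Reactants: 12 (4-fluorophenyl)[2-(3-{2-[4-(benzyloxy)-3-hydroxyphenyl]ethyl}phenoxy)-3-methoxyphenyl]methanone
Product: 13 17-membered macrocyclic diaryl ketone (O-benzyl)
Conditions: Cs2CO3, DMSO, 110 °C, slow addition of 12 (final ca. 2 mM)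
Reagents that add atoms: none
Why: Intramolecular SNAr of the ring-C phenoxide at the unhindered fluoride para to the benzoyl carbonyl (Meisenheimer intermediate stabilised by the ketone), the reaction type used to prepare macrocyclic aryl ether ketones under pseudo-high dilution, closing the 17-membered ring at the only electrophilic site left.

**Step 9**
Reactants: 13 17-membered macrocyclic diaryl ketone (O-benzyl)
Product: 16 18-membered macrocyclic diarylalkyne (O-benzyl), via macrocyclic diazoalkene 14 (not isolated), via macrocyclic alkylidene carbene 15 (not isolated)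
Conditions: TMSCHN2, n-BuLi, THF, −78 °C; then 13, −78 °C → rt, then 50 °C
Reagents that add atoms: trimethylsilyldiazomethane, C[Si](C)(C)C=[N+]=[N-]
Why: Proposed new method: the closest known reaction type is the Colvin rearrangement of acyclic diaryl ketones to diarylalkynes, which is asked here to act on a ketone embedded in a macrocycle so that the aryl shift enlarges the ring. Lithiated trimethylsilyldiazomethane should add to the carbonyl of 13, the β-silyl alkoxide should lose lithium trimethylsilanolate (Peterson elimination) to give diazoalkene 14, and loss of N2 on warming should give alkylidene carbene 15. A Fritsch–Buttenberg–Wiechell 1,2-aryl shift to the carbene carbon then forms the new aryl–C(sp) bond and the C≡C bridge; no ring is closed, the existing 17-membered ring simply growing to 18 members by insertion of one carbon. No stereocentre is created, and no regiocontrol is needed because migration of either ring A or ring D (the electron-rich para-aryloxyphenyl ring D is expected) gives the same alkyne. The selectivity required is clean carbonyl addition followed by aryl shift faster than interception of the carbene by the neighbouring ortho aryloxy oxygen or by solvent. The ketone has no α-hydrogen (no enolisation), diarylalkylidene carbenes rearrange extremely fast, and the two meta-phenylene and two ether hinges should let the 18-membered ring accept a slightly bent C–C≡C–C unit.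

**Step 10**
Reactants: 16 18-membered macrocyclic diarylalkyne (O-benzyl)
Product: 17 target macrocycle (CNP0309263.0)
Conditions: H2 (1–3 atm), 10% Pd/C, EtOAc–EtOH, rt
Reagents that add atoms: none
Why: Heterogeneous catalytic hydrogenation should saturate the diarylalkyne to the CH2–CH2 bridge and hydrogenolyse the benzyl ether in the same operation, while the diaryl ethers and the methyl ether are stable.

**Compound list**

1 | 2-fluoro-3-methoxybenzaldehyde | COc1cccc(C=O)c1F | starting material
2 | 3-hydroxybenzyl alcohol | OCc1cccc(O)c1 | starting material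
3 | 2-[3-(hydroxymethyl)phenoxy]-3-methoxybenzaldehyde | COc1cccc(C=O)c1Oc1cccc(CO)c1 | intermediate
4 | 1-bromo-4-fluorobenzene | Fc1ccc(Br)cc1 | starting material
5 | 4-fluorophenylmagnesium bromide (not isolated) | Fc1ccc([Mg]Br)cc1 | intermediate
6 | (4-fluorophenyl){2-[3-(hydroxymethyl)phenoxy]-3-methoxyphenyl}methanol (racemic) | COc1cccc(C(O)c2ccc(F)cc2)c1Oc1cccc(CO)c1 | intermediate
7 | 3-[2-(4-fluorobenzoyl)-6-methoxyphenoxy]benzaldehyde | COc1cccc(C(=O)c2ccc(F)cc2)c1Oc1cccc(C=O)c1 | intermediate
8 | 4-(benzyloxy)-3-hydroxybenzaldehyde | O=Cc1ccc(OCc2ccccc2)c(O)c1 | starting material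
9 | 2-(benzyloxy)-5-(hydroxymethyl)phenol | OCc1ccc(OCc2ccccc2)c(O)c1 | intermediate
10 | {[4-(benzyloxy)-3-hydroxyphenyl]methyl}triphenylphosphonium bromide | [Br-].Oc1cc(C[P+](c2ccccc2)(c2ccccc2)c2ccccc2)ccc1OCc1ccccc1 | intermediate
11 | (4-fluorophenyl)[2-(3-{2-[4-(benzyloxy)-3-hydroxyphenyl]ethenyl}phenoxy)-3-methoxyphenyl]methanone (E/Z mixture) | COc1cccc(C(=O)c2ccc(F)cc2)c1Oc1cccc(C=Cc2ccc(OCc3ccccc3)c(O)c2)c1 | intermediate
12 | (4-fluorophenyl)[2-(3-{2-[4-(benzyloxy)-3-hydroxyphenyl]ethyl}phenoxy)-3-methoxyphenyl]methanone | COc1cccc(C(=O)c2ccc(F)cc2)c1Oc1cccc(CCc2ccc(OCc3ccccc3)c(O)c2)c1 | intermediate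
13 | 17-membered macrocyclic diaryl ketone (O-benzyl): ring A joined to ring D through C=O | COc1cccc2c1Oc1cccc(c1)CCc1ccc(OCc3ccccc3)c(c1)Oc1ccc(cc1)C2=O | intermediate
14 | macrocyclic diazoalkene (diazomethylidene at the former carbonyl carbon; not isolated) | COc1cccc2c1Oc1cccc(c1)CCc1ccc(OCc3ccccc3)c(c1)Oc1ccc(cc1)C2=C=[N+]=[N-] | intermediate
15 | macrocyclic alkylidene carbene (not isolated) | COc1cccc2c1Oc1cccc(c1)CCc1ccc(OCc3ccccc3)c(c1)Oc1ccc(cc1)C2=[C] | intermediate
16 | 18-membered macrocyclic diarylalkyne (O-benzyl): ring A joined to ring D through C≡C | COc1cccc2c1Oc1cccc(c1)CCc1ccc(OCc3ccccc3)c(c1)Oc1ccc(cc1)C#C2 | intermediate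
17 | target macrocycle CNP0309263.0 (achiral) | COc1cccc2c1Oc1cccc(c1)CCc1ccc(O)c(c1)Oc1ccc(cc1)CC2 | target

**Step count**

Total: 10 steps. Longest linear sequence: 8 steps (1, 2, 3, 6, 7, 8, 9, 10); steps 4 and 5 form the side branch that joins at step 6.

**Steps most likely to fail**

Step 9 (the step marked as a proposed new method). The bulky lithiated diazo reagent may fail to add to the crowded, electron-rich carbonyl. The carbene may also be diverted before the aryl shift (attack by the ortho aryloxy oxygen, insertion), or ring strain may oppose formation of a near-linear alkyne inside the ring. The fallback uses known chemistry and avoids both the carbene and the alkyne. Setting out from 13, methylenation with methylenetriphenylphosphorane (Ph3P=CH2, THF) should give the macrocyclic exocyclic 1,1-diarylethene F1. Treatment with [hydroxy(tosyloxy)iodo]benzene in 95% methanol is the known oxidative rearrangement of 1,1-diarylethenes to deoxybenzoins, which also enlarges benzo-fused methylenecycloalkanes by one carbon. It should shift ring D by a cationic 1,2-aryl migration and give the ring-expanded 18-membered aryl benzyl ketone F2; the regioisomer from migration of ring A would serve equally. Hydrogenolysis over Pd/C under H2 in acetic acid with a trace of HClO4 should then remove the benzylic carbonyl oxygen and the benzyl ether together, returning to the route at 17.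

Step 8. At the temperature needed for ketone-activated substitution, intermolecular ether formation (oligomerisation) may outrun closure of the 17-membered ring, or the dilute reaction may stall. The fallback forms this ether intermolecularly and closes the ring at the B–C bridge instead. Setting out from 7 and 9, SNAr (K2CO3, DMSO, 110 °C) should give 3-[2-(4-{2-(benzyloxy)-5-(hydroxymethyl)phenoxy}benzoyl)-6-methoxyphenoxy]benzaldehyde F3. PPh3·HBr in MeCN should convert its benzylic alcohol into the phosphonium bromide F4. Intramolecular Wittig reaction under high dilution (K2CO3, 18-crown-6, CH2Cl2, reflux, slow addition) should close the ring as the macrocyclic stilbene ketone F5 (E/Z mixture). Diimide reduction as in step 7 returns to the route at 13.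

Step 1. Substitution at the carbon flanked by the methoxy and formyl groups may be slow, and the aldehyde may degrade under prolonged hot basic conditions before conversion is complete. The fallback sets out from 2 and uses the base-stable nitrile as activating group. SNAr with commercial 2-fluoro-3-methoxybenzonitrile (COc1cccc(C#N)c1F; K2CO3, DMF, 80–100 °C) should give 2-[3-(hydroxymethyl)phenoxy]-3-methoxybenzonitrile F6. Reduction with DIBAL-H (2.2 equiv, toluene, −78 °C; aqueous HCl) should convert the nitrile to the aldehyde and return to the route at 3.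

**Further compounds**

F1 | step 9 | macrocyclic exocyclic 1,1-diarylethene (C=CH2 in place of C=O of 13) | COc1cccc2c1Oc1cccc(c1)CCc1ccc(OCc3ccccc3)c(c1)Oc1ccc(cc1)C2=C
F2 | step 9 | ring-expanded 18-membered aryl benzyl ketone (ring A–C(=O)–CH2–ring D, O-benzyl) | COc1cccc2c1Oc1cccc(c1)CCc1ccc(OCc3ccccc3)c(c1)Oc1ccc(cc1)CC2=O
F3 | step 8 | 3-[2-(4-{2-(benzyloxy)-5-(hydroxymethyl)phenoxy}benzoyl)-6-methoxyphenoxy]benzaldehyde | COc1cccc(C(=O)c2ccc(Oc3cc(CO)ccc3OCc3ccccc3)cc2)c1Oc1cccc(C=O)c1
F4 | step 8 | phosphonium bromide of F3 (CH2OH replaced by CH2PPh3+ Br−) | [Br-].COc1cccc(C(=O)c2ccc(Oc3cc(C[P+](c4ccccc4)(c4ccccc4)c4ccccc4)ccc3OCc3ccccc3)cc2)c1Oc1cccc(C=O)c1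
F5 | step 8 | macrocyclic stilbene ketone (E/Z mixture; CH=CH in place of the B–C CH2CH2 of 13) | COc1cccc2c1Oc1cccc(c1)C=Cc1ccc(OCc3ccccc3)c(c1)Oc1ccc(cc1)C2=O
F6 | step 1 | 2-[3-(hydroxymethyl)phenoxy]-3-methoxybenzonitrile | COc1cccc(C#N)c1Oc1cccc(CO)c1
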